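The route rests on opening the dihydropyran at C4–C5, C1–C9 and O2–C1. It exploits the fact that C1 and C4 are attached to the adjacent cyclopentane carbons C9 and C5 and that C1 and C3 are 1,5-related carbonyl carbons, the product pattern of an enol–alkene photocycloaddition followed by retro-aldol cleavage. One irradiation of a cyclopentene with triformylmethane should therefore forge both C–C bonds, close the lactol ring and set C5, C9 and C1. The precursor is an enantiopure cyclopent-2-enol from 2-deoxy-D-ribose: free tertiary C8 hydroxyl on the α face, C10 TBS ether and C7 PMB ether on the β face.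

Key step: step 9

Remark: iridoid numbering is used (C1 acetal carbon; O2; C3=C4; C5/C9 ring fusion; C6; C7; C8; C10 on C8; C11 on C4), β is the face of H5 and H9, and triformylmethane is taken as a purchasable reagent that exists as its enol.

Step 1
Reactants: 1 2-deoxy-D-ribose
Product: 2 (2R,3S)-hex-5-ene-1,2,3-triol
Conditions: Ph3PCH3Br (3.2 equiv), KOtBu (3.0 equiv), THF, 0 °C to reflux
Reagents that add atoms: methyltriphenylphosphonium bromide, C[P+](c1ccccc1)(c1ccccc1)c1ccccc1.[Br-]
Why: Wittig methylenation of the open-chain aldehyde form of the free sugar, with the extra ylide acting as base for the hydroxyl groups; the two carbinol centres (later C7 and C8) are not involved.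

Step 2
Reactants: 2 (2R,3S)-hex-5-ene-1,2,3-triol
Product: 3 (1S)-1-[(4R)-2,2-dimethyl-1,3-dioxolan-4-yl]but-3-en-1-ol
Conditions: 2,2-dimethoxypropane, p-TsOH·H2O (cat.), acetone, 0 °C to rt
Reagents that add atoms: 2,2-dimethoxypropane, COC(C)(C)OC
Why: Acid-catalysed ketal exchange under equilibrating conditions, in which the terminal 1,3-dioxolane should be favoured over the internal one that would have to be cis-4,5-disubstituted in this erythro triol, so that only the future C7 hydroxyl stays free.

Step 3
Reactants: 3 (1S)-1-[(4R)-2,2-dimethyl-1,3-dioxolan-4-yl]but-3-en-1-ol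
Product: 4 (4R)-4-[(1S)-1-(4-methoxybenzyloxy)but-3-en-1-yl]-2,2-dimethyl-1,3-dioxolane
Conditions: NaH, 4-methoxybenzyl chloride, Bu4NI (cat.), THF/DMF, 0 °C to rt
Reagents that add atoms: 4-methoxybenzyl chloride, COc1ccc(CCl)cc1
Why: Williamson etherification of the single free secondary hydroxyl; the PMB ether is chosen because its oxygen can chelate magnesium in step 7 and because it is later removed oxidatively under neutral conditions.

Step 4
Reactants: 4 (4R)-4-[(1S)-1-(4-methoxybenzyloxy)but-3-en-1-yl]-2,2-dimethyl-1,3-dioxolane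
Product: 5 (2R,3S)-3-(4-methoxybenzyloxy)hex-5-ene-1,2-diol
Conditions: AcOH/H2O (4:1), 40 °C
Reagents that add atoms: none
Why: Mild aqueous-acid hydrolysis of the isopropylidene ketal, conditions under which the PMB ether and the terminal alkene are stable.

Step 5
Reactants: 5 (2R,3S)-3-(4-methoxybenzyloxy)hex-5-ene-1,2-diol
Product: 6 (2R,3S)-1-(tert-butyldimethylsilyloxy)-3-(4-methoxybenzyloxy)hex-5-en-2-ol
Conditions: TBSCl (1.05 equiv), imidazole, CH2Cl2, −20 to 0 °C
Reagents that add atoms: tert-butyldimethylsilyl chloride, CC(C)(C)[Si](C)(C)Cl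
Why: Sterically controlled silylation of the primary hydroxyl beside the secondary one; the silyl ether is a poor donor that should not compete for magnesium in step 7 and it is fluoride-labile at the end.

Step 6
Reactants: 6 (2R,3S)-1-(tert-butyldimethylsilyloxy)-3-(4-methoxybenzyloxy)hex-5-en-2-ol
Product: 7 (3S)-1-(tert-butyldimethylsilyloxy)-3-(4-methoxybenzyloxy)hex-5-en-2-one
Conditions: Dess–Martin periodinane, CH2Cl2, 0 °C to rt
Reagents that add atoms: none
Why: Dess–Martin oxidation of the secondary alcohol under non-basic conditions that should not epimerise the α-alkoxy centre C7.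

Step 7
Reactants: 7 (3S)-1-(tert-butyldimethylsilyloxy)-3-(4-methoxybenzyloxy)hex-5-en-2-one
Product: 8 (3R,4S)-3-[(tert-butyldimethylsilyloxy)methyl]-4-(4-methoxybenzyloxy)hepta-1,6-dien-3-ol
Conditions: MgBr2·OEt2, CH2Cl2, −78 °C; then CH2=CHMgBr (THF solution), −78 °C
Reagents that add atoms: vinylmagnesium bromide, C=C[Mg]Br
Why: Chelation-controlled Grignard addition (Cram chelate model): magnesium bridges the ketone oxygen and the C7 PMB ether oxygen in a five-membered ring and vinyl adds to the carbonyl face on the side of the C7 hydrogen, away from the allyl group, which sets C8 as R with its hydroxyl trans to the C7 oxygen in the later ring.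

Step 8
Reactants: 8 (3R,4S)-3-[(tert-butyldimethylsilyloxy)methyl]-4-(4-methoxybenzyloxy)hepta-1,6-dien-3-ol
Product: 9 (1R,5S)-1-[(tert-butyldimethylsilyloxy)methyl]-5-(4-methoxybenzyloxy)cyclopent-2-en-1-ol
Conditions: second-generation Grubbs catalyst (H2IMes)(PCy3)Cl2Ru=CHPh (3 mol %), CH2Cl2, 40 °C
Reagents that add atoms: none
Why: Ring-closing metathesis of the 1,6-diene to the cyclopentene with loss of ethylene, a closure that tolerates a free tertiary allylic hydroxyl.

Step 9
Reactants: 9 (1R,5S)-1-[(tert-butyldimethylsilyloxy)methyl]-5-(4-methoxybenzyloxy)cyclopent-2-en-1-ol; 10 triformylmethane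
Product: 13 iridoid lactol 4-carbaldehyde (1β-OH; 5βH/9βH; 7β-OPMB; 8α-OH; 10-OTBS), via cyclobutanol photoadduct 11 (not isolated), via ring-opened dialdehyde enol 12 (not isolated)
Conditions: 10 (3 equiv), hν (medium-pressure Hg lamp, Pyrex filter), degassed MeCN, 0 °C; then rt in the dark
Reagents that add atoms: none
Why: Light excites the hydrogen-bonded enol of 10, whose triplet adds across C5=C9 through a 1,4-diradical to the cis-fused cyclobutanol 11 (new bonds C4–C5 and C1–C9), and relief of ring strain together with the doubly formyl-stabilised carbanion at C4 then drives retro-aldol cleavage of C1–C4 to the 1,5-dialdehyde enol 12, which closes to the lactol. The closest known reaction type is the de Mayo reaction of formyl-substituted 1,3-dicarbonyl enols with cyclopentenes. The pyran ring closes by 6-exo-trig addition of the C3 enol oxygen to the C1 aldehyde (bond O2–C1). C5 and C9 are set together, because the four-membered ring can only be cis-fused and the enol should approach the α face, which carries only the small free C8 hydroxyl, while the C10 silyloxymethyl group and the C7 PMB ether block the β face; C1 is set under thermodynamic control in the equilibrating lactol, with its hydroxyl β and trans to the C9–C8 bond. The step needs head-to-tail regiochemistry, which the quaternary C8 next to C9 should secure by directing the fully substituted C4 to the less hindered C5, and because 10 has threefold symmetry the dicarbonyl partner itself raises no regiochemical question.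

Step 10
Reactants: 13 iridoid lactol 4-carbaldehyde; 14 isovaleric anhydride
Product: 15 1β-O-isovaleryl iridoid 4-carbaldehyde (7β-OPMB; 8α-OH; 10-OTBS)
Conditions: 14 (1.3 equiv), pyridine, DMAP (cat.), CH2Cl2, −20 to 0 °C
Reagents that add atoms: none
Why: DMAP-catalysed acylation of the anomeric hydroxyl of the equilibrating lactol, expected to give the β-ester (trans to the C9–C8 bond, the less hindered and anomerically favoured arrangement) while the hindered tertiary C8 hydroxyl stays untouched.

Step 11
Reactants: 15 1β-O-isovaleryl iridoid 4-carbaldehyde (7β-OPMB)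
Product: 16 1β-O-isovaleryl iridoid 4-carbaldehyde with free 7β-OH (8α-OH; 10-OTBS)
Conditions: DDQ, CH2Cl2/pH 7 phosphate buffer, 0 °C
Reagents that add atoms: none
Why: Oxidative PMB ether cleavage by DDQ through the benzylic oxocarbenium ion, under buffered neutral conditions that should leave the anomeric ester, the silyl ether and the electron-poor formyl enol ether intact.

Step 12
Reactants: 17 p-coumaric acid
Product: 19 (E)-3-[4-(tert-butyldimethylsilyloxy)phenyl]prop-2-enoic acid, via bis-silylated coumarate 18 (not isolated)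
Conditions: TBSCl (2.3 equiv), imidazole, DMF, rt; then AcOH, THF/H2O, rt
Reagents that add atoms: tert-butyldimethylsilyl chloride, CC(C)(C)[Si](C)(C)Cl
Why: Silylation of both acidic hydroxyls followed by selective hydrolysis of the far more labile silyl ester, which leaves the phenol protected so that it cannot compete in the esterification.

Step 13
Reactants: 16 1β-O-isovaleryl iridoid 4-carbaldehyde with free 7β-OH; 19 (E)-3-[4-(tert-butyldimethylsilyloxy)phenyl]prop-2-enoic acid
Product: 20 7β-O-(4-O-TBS-p-coumaroyl) 1β-O-isovaleryl iridoid 4-carbaldehyde (8α-OH; 10-OTBS)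
Conditions: DCC, DMAP (cat.), CH2Cl2, 0 °C to rt
Reagents that add atoms: none
Why: Steglich esterification of the only acylable hydroxyl (secondary C7–OH; the tertiary C8–OH is inert here), placed after the photochemical step so that the cinnamate chromophore is never irradiated.

Step 14
Reactants: 20 7β-O-(4-O-TBS-p-coumaroyl) 1β-O-isovaleryl iridoid 4-carbaldehyde
Product: 21 11-oxo-luzonoid A (C11 aldehyde with free phenol; free C8 and C10 hydroxyls)
Conditions: HF·pyridine, pyridine, THF, 0 °C to rt
Reagents that add atoms: none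
Why: Fluoride-mediated cleavage of the aryl and the primary alkyl silyl ether at the aldehyde stage, where the pyran double bond is a vinylogous formate and therefore much less acid-sensitive than the allylic-alcohol enol ether of the target.

Step 15
Reactants: 21 11-oxo-luzonoid A
Product: 22 luzonoid A
Conditions: NaBH4, CeCl3·7H2O, MeOH, −78 °C
Reagents that add atoms: none
Why: Luche reduction, in which cerium-activated borohydride in methanol should deliver hydride 1,2 to the C11 aldehyde at low temperature without touching the cinnamate, the anomeric ester or the enol ether.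

Compound list

1 | 2-deoxy-D-ribose ((3S,4R)-3,4,5-trihydroxypentanal, drawn open-chain) | O=CC[C@H](O)[C@H](O)CO | starting material
2 | (2R,3S)-hex-5-ene-1,2,3-triol | C=CC[C@H](O)[C@H](O)CO | intermediate
3 | (1S)-1-[(4R)-2,2-dimethyl-1,3-dioxolan-4-yl]but-3-en-1-ol | C=CC[C@H](O)[C@H]1COC(C)(C)O1 | intermediate
4 | (4R)-4-[(1S)-1-(4-methoxybenzyloxy)but-3-en-1-yl]-2,2-dimethyl-1,3-dioxolane | C=CC[C@H](OCc1ccc(OC)cc1)[C@H]2COC(C)(C)O2 | intermediate
5 | (2R,3S)-3-(4-methoxybenzyloxy)hex-5-ene-1,2-diol | C=CC[C@H](OCc1ccc(OC)cc1)[C@H](O)CO | intermediate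
6 | (2R,3S)-1-(tert-butyldimethylsilyloxy)-3-(4-methoxybenzyloxy)hex-5-en-2-ol | C=CC[C@H](OCc1ccc(OC)cc1)[C@H](O)CO[Si](C)(C)C(C)(C)C | intermediate
7 | (3S)-1-(tert-butyldimethylsilyloxy)-3-(4-methoxybenzyloxy)hex-5-en-2-one | C=CC[C@H](OCc1ccc(OC)cc1)C(=O)CO[Si](C)(C)C(C)(C)C | intermediate
8 | (3R,4S)-3-[(tert-butyldimethylsilyloxy)methyl]-4-(4-methoxybenzyloxy)hepta-1,6-dien-3-ol | C=CC[C@H](OCc1ccc(OC)cc1)[C@](O)(CO[Si](C)(C)C(C)(C)C)C=C | intermediate
9 | (1R,5S)-1-[(tert-butyldimethylsilyloxy)methyl]-5-(4-methoxybenzyloxy)cyclopent-2-en-1-ol (key-step precursor; C7 S, C8 R; alkene C5=C9) | C1C=C[C@@](O)(CO[Si](C)(C)C(C)(C)C)[C@H]1OCc2ccc(OC)cc2 | intermediate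
10 | triformylmethane (2-formylmalonaldehyde; present and reacting as its hydroxymethylene enol) | O=CC(C=O)C=O | starting material
11 | cyclobutanol photoadduct, not isolated: cis-fused bicyclo[3.2.0]heptane with the cyclobutane C1–C9–C5–C4 on the α face; C4 carries two formyl groups; C1 carries OH (either epimer, destroyed in the next event) | OC1[C@@H]2[C@@](O)(CO[Si](C)(C)C(C)(C)C)[C@@H](OCc3ccc(OC)cc3)C[C@@H]2C1(C=O)C=O | intermediate
12 | ring-opened dialdehyde enol, not isolated: cis-1,2-disubstituted cyclopentane with the C1 formyl group on C9 and the 2-(hydroxymethylene)malonaldehyde unit on C5 | O=C[C@@H]1[C@@](O)(CO[Si](C)(C)C(C)(C)C)[C@@H](OCc2ccc(OC)cc2)C[C@@H]1C(C=O)=CO | intermediate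
13 | (1R,4aS,6S,7R,7aS)-7-[(tert-butyldimethylsilyloxy)methyl]-1,7-dihydroxy-6-(4-methoxybenzyloxy)-1,4a,5,6,7,7a-hexahydrocyclopenta[c]pyran-4-carbaldehyde (iridoid lactol 4-carbaldehyde, key-step product) | O[C@@H]1OC=C(C=O)[C@H]2C[C@H](OCc3ccc(OC)cc3)[C@](O)(CO[Si](C)(C)C(C)(C)C)[C@@H]12 | intermediate
14 | isovaleric anhydride (3-methylbutanoic anhydride) | CC(C)CC(=O)OC(=O)CC(C)C | starting material
15 | (1S,4aS,6S,7R,7aS)-7-[(tert-butyldimethylsilyloxy)methyl]-4-formyl-7-hydroxy-6-(4-methoxybenzyloxy)-1,4a,5,6,7,7a-hexahydrocyclopenta[c]pyran-1-yl 3-methylbutanoate | CC(C)CC(=O)O[C@@H]1OC=C(C=O)[C@H]2C[C@H](OCc3ccc(OC)cc3)[C@](O)(CO[Si](C)(C)C(C)(C)C)[C@@H]12 | intermediate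
16 | (1S,4aS,6S,7R,7aS)-7-[(tert-butyldimethylsilyloxy)methyl]-4-formyl-6,7-dihydroxy-1,4a,5,6,7,7a-hexahydrocyclopenta[c]pyran-1-yl 3-methylbutanoate | CC(C)CC(=O)O[C@@H]1OC=C(C=O)[C@H]2C[C@H](O)[C@](O)(CO[Si](C)(C)C(C)(C)C)[C@@H]12 | intermediate
17 | p-coumaric acid ((E)-3-(4-hydroxyphenyl)prop-2-enoic acid) | OC(=O)/C=C/c1ccc(O)cc1 | starting material
18 | bis-silylated coumarate, not isolated: tert-butyldimethylsilyl (E)-3-[4-(tert-butyldimethylsilyloxy)phenyl]prop-2-enoate | CC(C)(C)[Si](C)(C)OC(=O)/C=C/c1ccc(O[Si](C)(C)C(C)(C)C)cc1 | intermediate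
19 | (E)-3-[4-(tert-butyldimethylsilyloxy)phenyl]prop-2-enoic acid | OC(=O)/C=C/c1ccc(O[Si](C)(C)C(C)(C)C)cc1 | intermediate
20 | (1S,4aS,6S,7R,7aS)-7-[(tert-butyldimethylsilyloxy)methyl]-4-formyl-7-hydroxy-6-{(E)-3-[4-(tert-butyldimethylsilyloxy)phenyl]prop-2-enoyloxy}-1,4a,5,6,7,7a-hexahydrocyclopenta[c]pyran-1-yl 3-methylbutanoate | CC(C)CC(=O)O[C@@H]1OC=C(C=O)[C@H]2C[C@H](OC(=O)/C=C/c3ccc(O[Si](C)(C)C(C)(C)C)cc3)[C@](O)(CO[Si](C)(C)C(C)(C)C)[C@@H]12 | intermediate
21 | 11-oxo-luzonoid A: (1S,4aS,6S,7R,7aS)-4-formyl-7-hydroxy-7-(hydroxymethyl)-6-[(E)-3-(4-hydroxyphenyl)prop-2-enoyloxy]-1,4a,5,6,7,7a-hexahydrocyclopenta[c]pyran-1-yl 3-methylbutanoate | CC(C)CC(=O)O[C@@H]1OC=C(C=O)[C@H]2C[C@H](OC(=O)/C=C/c3ccc(O)cc3)[C@](O)(CO)[C@@H]12 | intermediate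
22 | luzonoid A: (1S,4aS,6S,7R,7aS)-7-hydroxy-4,7-bis(hydroxymethyl)-6-[(E)-3-(4-hydroxyphenyl)prop-2-enoyloxy]-1,4a,5,6,7,7a-hexahydrocyclopenta[c]pyran-1-yl 3-methylbutanoate | CC(C)CC(=O)O[C@@H]1OC=C(CO)[C@H]2C[C@H](OC(=O)/C=C/c3ccc(O)cc3)[C@](O)(CO)[C@@H]12 | target

Total step count: 15 (steps 1–15, of which step 12 is the one-step side branch to acid 19).
Longest linear sequence: 14 steps (steps 1–11 and 13–15) from 2-deoxy-D-ribose.

Steps most likely to fail

1. Step 9. The photocycloaddition may be inefficient or unselective. Possible failures are head-to-head addition, attack on the β face, secondary photolysis of the formyl enol ether product under the same light, and acid-promoted loss of the tertiary allylic hydroxyl by the strongly acidic tricarbonyl partner. The fallback sets out from 9 and changes the dicarbonyl partner and the oxidation state in which C11 is carried. Cyclopentene 9 is irradiated with methyl diformylacetate (methyl 2-formyl-3-oxopropanoate, used as its enol), a much weaker acid whose photoproduct absorbs at shorter wavelength, to give the C4 methyl ester lactol F1. The anomeric hydroxyl is silylated (TESCl, imidazole, CH2Cl2) to the 1-O-triethylsilyl ester acetal F2. The vinylogous carbonate ester is reduced with iBu2AlH (CH2Cl2, −78 °C) to the C11 allylic alcohol F3. Oxidation with MnO2 (CH2Cl2, rt) gives the 1-O-triethylsilyl C11 aldehyde F4. Selective removal of the labile anomeric silyl group (AcOH/THF/H2O, 0 °C) brings the route back at lactol aldehyde 13.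

2. Step 7. Facial selectivity may be poor if magnesium does not hold the C7 ether oxygen, so that open-chain Felkin–Anh addition competes, and the Grignard reagent may enolise the ketone. The fallback sets out from 7 and replaces substrate control by reagent control. Methylenation of 7 with Cp2TiMe2 (toluene, 65 °C), a non-basic reagent that should not epimerise C7, gives the 2-methylene silyl ether F5. Bu4NF (THF, 0 °C) frees the 2-substituted allylic alcohol F6. Sharpless asymmetric epoxidation (Ti(OiPr)4, L-(+)-diethyl tartrate, tBuOOH, 4 Å sieves, CH2Cl2, −20 °C) touches only the allylic alcohol alkene and gives the 2,2-disubstituted epoxy alcohol F7. L-(+)-tartrate is the enantiomer that converts (E)-2-alken-1-ols into (2S,3S)-epoxy alcohols, and the same face preference gives the C8 configuration needed here. Silylation (TBSCl, imidazole) gives the epoxy silyl ether F8. Excess dimethylsulfonium methylide (Me3SI, n-BuLi, THF, −10 °C to rt) opens the epoxide at its CH2 terminus (C9) and eliminates dimethyl sulfide, which turns the epoxide into the vinyl carbinol and rejoins the route at diene 8.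

3. Step 15. In the unprotected polyol the anomeric isovalerate may be lost by methanolysis or hydride attack, the coumarate may migrate under the basic borohydride medium, and the polar product may be hard to isolate. The fallback sets out from 20 and reverses the order of the last two operations. Luche reduction (NaBH4, CeCl3·7H2O, MeOH/THF, −78 °C) on the still silylated, lipophilic aldehyde gives the bis-silyl C11 alcohol F9, which can be purified on silica. Both silyl groups are then removed with buffered fluoride (Et3N·3HF, MeCN/THF, rt), which arrives directly at 22.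

Further compounds

F1 | step 9 | methyl (1R,4aS,6S,7R,7aS)-7-[(tert-butyldimethylsilyloxy)methyl]-1,7-dihydroxy-6-(4-methoxybenzyloxy)-1,4a,5,6,7,7a-hexahydrocyclopenta[c]pyran-4-carboxylate (C4 methyl ester lactol) | O[C@@H]1OC=C(C(=O)OC)[C@H]2C[C@H](OCc3ccc(OC)cc3)[C@](O)(CO[Si](C)(C)C(C)(C)C)[C@@H]12
F2 | step 9 | 1β-O-triethylsilyl acetal of F1 | CC[Si](CC)(CC)O[C@@H]1OC=C(C(=O)OC)[C@H]2C[C@H](OCc3ccc(OC)cc3)[C@](O)(CO[Si](C)(C)C(C)(C)C)[C@@H]12
F3 | step 9 | C11 allylic alcohol from F2 (1β-O-triethylsilyl; 7β-OPMB; 8α-OH; 10-OTBS) | CC[Si](CC)(CC)O[C@@H]1OC=C(CO)[C@H]2C[C@H](OCc3ccc(OC)cc3)[C@](O)(CO[Si](C)(C)C(C)(C)C)[C@@H]12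
F4 | step 9 | 1β-O-triethylsilyl acetal of lactol aldehyde 13 | CC[Si](CC)(CC)O[C@@H]1OC=C(C=O)[C@H]2C[C@H](OCc3ccc(OC)cc3)[C@](O)(CO[Si](C)(C)C(C)(C)C)[C@@H]12
F5 | step 7 | tert-butyl{[(3S)-3-(4-methoxybenzyloxy)-2-methylidenehex-5-en-1-yl]oxy}dimethylsilane | C=CC[C@H](OCc1ccc(OC)cc1)C(=C)CO[Si](C)(C)C(C)(C)C
F6 | step 7 | (3S)-3-(4-methoxybenzyloxy)-2-methylidenehex-5-en-1-ol | C=CC[C@H](OCc1ccc(OC)cc1)C(=C)CO
F7 | step 7 | {(2S)-2-[(1S)-1-(4-methoxybenzyloxy)but-3-en-1-yl]oxiran-2-yl}methanol | C=CC[C@H](OCc1ccc(OC)cc1)[C@]2(CO)CO2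
F8 | step 7 | tert-butyldimethylsilyl ether of F7 | C=CC[C@H](OCc1ccc(OC)cc1)[C@]2(CO[Si](C)(C)C(C)(C)C)CO2
F9 | step 15 | bis-silyl luzonoid A (C10 O-TBS and phenol O-TBS; free C11 alcohol) | CC(C)CC(=O)O[C@@H]1OC=C(CO)[C@H]2C[C@H](OC(=O)/C=C/c3ccc(O[Si](C)(C)C(C)(C)C)cc3)[C@](O)(CO[Si](C)(C)C(C)(C)C)[C@@H]12
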